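**Retrosynthetic overview**
1. The C22–C23 oxirane is made last, by hydroxyl-directed epoxidation of the (21S)-allylic alcohol under A1,3 control.
2. The cyclohexane is made by epoxide-triggered cation–olefin cyclisation of (10S,11S)-epoxide 27. It closes C6–C11, the bond closed in iridal biogenesis, and gives a bicyclic C7 cation. A C3 enol silane captures the cation, and the sacrificial ring A (here a tetrahydropyran) is then fragmented. This frees the C3 hydroxypropyl arm and the C2=C7 enal, as ring-A cleavage does in nature.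
3. Compound 27 is assembled from dihydropyran (C3–C7), a Sharpless C5 epoxy linchpin (C8–C12) and a 9-oxygenated farnesyl sulfone (C13–C24). The joins are at C7–C8 and C12–C13.
4. The sulfone comes from prenal, an allenylboronate and but-3-yn-1-ol, by two Zr-catalysed carboaluminations and one Negishi coupling.
5. Ring order: C10–C11 oxirane (step 3), then the cyclohexane (step 16, which consumes that oxirane and the purchased pyran ring), then the C22–C23 oxirane (step 18).

Assumption: iridal numbering is used (C1 = CHO, C3 = CH2OH, ring = C6–C11, C21 = carbinol, C22/C23 = oxirane). The presumed biosynthesis is taken as epoxide-triggered cation–olefin cyclisation forming C6–C11, giving a bicyclic C7 cation, followed by fragmentation of ring A.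

**Route**

Step 1
Reactants: 1 but-3-yn-1-ol
Product: 3 pent-2-yne-1,5-diol, via dilithio alkynolate 2 (not isolated)
Conditions: n-BuLi (2.1 equiv), THF, −78 to 0 °C; (CH2O)n, 0 °C to rt; aq. work-up
Reagents that add atoms: formaldehyde (as paraformaldehyde) C=O
Why: Hydroxymethylation of a lithium acetylide adds C12, and no stereocentre is formed.

Step 2
Reactants: 3 pent-2-yne-1,5-diol
Product: 5 (E)-2,3-dimethylpent-2-ene-1,5-diol, via alkenylmagnesium bromide 4 (not isolated)
Conditions: MeMgBr (5 equiv), CuI (20 mol %), THF, −10 °C to rt; then MeI (excess), DMPU, rt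
Reagents that add atoms: methylmagnesium bromide C[Mg]Br; iodomethane CI
Why: Alkoxide-directed Cu-catalysed anti-carbomagnesiation of a propargylic alcohol, followed by Cu-catalysed (Kochi-type) methylation of the chelated alkenyl Grignard with retention, puts the two methyl groups trans; the regiochemistry of the first addition does not matter because both alkyne carbons end up methylated.

Step 3
Reactants: 5 (E)-2,3-dimethylpent-2-ene-1,5-diol
Product: 6 (2S,3S)-2,3-epoxy-2,3-dimethylpentane-1,5-diol
Conditions: Ti(OiPr)4 (10 mol %), L-(+)-DIPT (12 mol %), t-BuOOH, 4 Å MS, CH2Cl2, −20 °C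
Reagents that add atoms: tert-butyl hydroperoxide CC(C)(C)OO
Why: Katsuki–Sharpless asymmetric epoxidation of a fast-reacting tetrasubstituted allylic alcohol with the L-(+)-tartrate delivers oxygen to the same face as in geraniol, giving 2S,3S and thereby setting C11 and C10.

Step 4
Reactants: 6 (2S,3S)-2,3-epoxy-2,3-dimethylpentane-1,5-diol
Product: 7 (2S,3S)-2,3-epoxy-5-iodo-2,3-dimethylpentan-1-ol
Conditions: PPh3 (1.05 equiv), I2 (1.05 equiv), imidazole (2.5 equiv), CH2Cl2, −10 °C
Reagents that add atoms: iodine II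
Why: Appel-type iodination takes the unhindered C8 hydroxyl and leaves the neopentyl-like C12 hydroxyl next to the fully substituted oxirane carbon, while imidazole buffers the acid-labile epoxide.

Step 5
Reactants: 7 (2S,3S)-2,3-epoxy-5-iodo-2,3-dimethylpentan-1-ol; 8 3,4-dihydro-2H-pyran
Product: 10 (2S,3S)-5-(3,4-dihydro-2H-pyran-6-yl)-2,3-epoxy-2,3-dimethylpentan-1-ol, via 6-lithio-3,4-dihydro-2H-pyran 9 (not isolated)
Conditions: 8 (3 equiv), t-BuLi (2.6 equiv), THF, −78 to 0 °C; then 7, DMPU, −78 °C to rt; base-washed silica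
Reagents that add atoms: none
Why: α-Lithiation of the cyclic enol ether and SN2 alkylation by the primary iodide form C7–C8; one equivalent of 9 only deprotonates the alcohol, the tetrasubstituted oxirane resists nucleophiles, and its trans substituents rule out intramolecular O-alkylation.

Step 6
Reactants: 11 3-methylbut-2-enal; 12 allenylboronic acid pinacol ester
Product: 13 (S)-6-methylhept-5-en-1-yn-4-ol
Conditions: (S)-TRIP phosphoric acid (5 mol %), 4 Å MS, toluene, −20 °C
Reagents that add atoms: none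
Why: Chiral-phosphoric-acid-catalysed propargylation proceeds through a closed six-membered SE2′ transition state, with the catalyst antipode chosen so that the Si face of the enal is attacked, which sets C21 as S.

Step 7
Reactants: 13 (S)-6-methylhept-5-en-1-yn-4-ol
Product: 14 (S)-4-(tert-butyldimethylsilyloxy)-6-methylhept-5-en-1-yne
Conditions: TBSCl, imidazole, DMF, rt
Reagents that add atoms: tert-butyldimethylsilyl chloride CC(C)(C)[Si](C)(C)Cl
Why: Standard silylation protects the ionisable allylic alcohol for the organometallic and Lewis-acid steps without touching C21.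

Step 8
Reactants: 14 (S)-4-(tert-butyldimethylsilyloxy)-6-methylhept-5-en-1-yne
Product: 16 (1E,4S)-4-(tert-butyldimethylsilyloxy)-1-iodo-2,6-dimethylhepta-1,5-diene, via alkenylalane 15 (not isolated)
Conditions: Me3Al (2.5 equiv), Cp2ZrCl2 (20 mol %), H2O (1 equiv), CH2Cl2, −25 °C; then I2, THF, −25 to 0 °C
Reagents that add atoms: trimethylaluminium C[Al](C)C; iodine II
Why: Negishi Zr-catalysed syn-carboalumination puts the methyl group on the internal alkyne carbon, and iodinolysis with retention fixes the E-C18=C19 olefin.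

Step 9
Reactants: 1 but-3-yn-1-ol
Product: 18 (E)-3-methylpent-2-ene-1,5-diol, via alkenylalane 17 (not isolated)
Conditions: Me3Al (3 equiv), Cp2ZrCl2 (25 mol %), CH2Cl2, 0 °C to rt; then n-BuLi, THF, (CH2O)n, −78 °C to rt
Reagents that add atoms: trimethylaluminium C[Al](C)C; formaldehyde (as paraformaldehyde) C=O
Why: Negishi syn-carboalumination followed by hydroxymethylation of the alanate with retention gives the E-C14=C15 olefin and adds C13.

Step 10
Reactants: 18 (E)-3-methylpent-2-ene-1,5-diol
Product: 20 (E)-3-methyl-5-(phenylsulfonyl)pent-3-en-1-ol, via allylic chloride 19 (not isolated)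
Conditions: NCS, Me2S, CH2Cl2, −20 to 0 °C, aq. wash; crude chloride, PhSO2Na, DMF, rt
Reagents that add atoms: sodium benzenesulfinate [Na+].[O-]S(=O)c1ccccc1
Why: Corey–Kim chlorination converts only the allylic hydroxyl, and S-alkylation of the sulfinate (SN2) keeps the E geometry, so the two hydroxyls are told apart without protection.

Step 11
Reactants: 20 (E)-3-methyl-5-(phenylsulfonyl)pent-3-en-1-ol
Product: 21 (E)-5-iodo-3-methylpent-2-en-1-yl phenyl sulfone
Conditions: PPh3, I2, imidazole, CH2Cl2, 0 °C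
Reagents that add atoms: iodine II
Why: Appel-type iodination of the remaining primary alcohol provides the zinc precursor.

Step 12
Reactants: 21 (E)-5-iodo-3-methylpent-2-en-1-yl phenyl sulfone; 16 (1E,4S)-4-(tert-butyldimethylsilyloxy)-1-iodo-2,6-dimethylhepta-1,5-diene
Product: 23 (2E,6E,9S)-9-(tert-butyldimethylsilyloxy)-3,7,11-trimethyldodeca-2,6,10-trien-1-yl phenyl sulfone, via alkylzinc iodide 22 (not isolated)
Conditions: Zn dust, LiCl, THF, 30 °C; then 16, PdCl2(dppf) (3 mol %), THF, rt
Reagents that add atoms: none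
Why: LiCl-promoted zinc insertion and a stereoretentive sp3–sp2 Negishi coupling form C17–C18; oxidative addition to the alkenyl iodide is much faster than ionisation of the allylic sulfone at rt.

Step 13
Reactants: 10 (2S,3S)-5-(3,4-dihydro-2H-pyran-6-yl)-2,3-epoxy-2,3-dimethylpentan-1-ol; 23 (2E,6E,9S)-9-(tert-butyldimethylsilyloxy)-3,7,11-trimethyldodeca-2,6,10-trien-1-yl phenyl sulfone
Product: 26 C13-phenylsulfonyl epoxy polyene (both C13 epimers), via epoxy triflate 24 (not isolated), via lithiated sulfone 25 (not isolated)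
Conditions: 10, n-BuLi (1.0 equiv), Et2O, −78 °C, then Tf2O (1.0 equiv), 10 min; 23, n-BuLi (1.05 equiv), THF–DMPU, −78 °C; cannulate, −78 to −30 °C
Reagents that add atoms: none
Why: Biellmann-type alkylation of an allylic sulfone carbanion forms C12–C13; triflating the preformed lithium alkoxide is acid-free and much faster than attack of Tf2O on the enol ether, and the triflate leaving group offsets the hindrance at the epoxy-carbinyl carbon.

Step 14
Reactants: 26 C13-phenylsulfonyl epoxy polyene (both C13 epimers)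
Product: 27 (10S,11S)-epoxy dihydropyranyl polyene (cyclisation precursor)
Conditions: PdCl2(dppp) (5 mol %), LiHBEt3 (2.2 equiv), THF, 0 °C, 1 h
Reagents that add atoms: none
Why: Pd-catalysed hydride desulfonylation via the π-allyl complex delivers hydride to the less substituted C13 and keeps the E-C14=C15 olefin in place, and the fully substituted oxirane is inert to SN2 hydride at 0 °C on this time scale.

Step 15
Reactants: 28 propanal
Product: 29 trimethyl(prop-1-en-1-yloxy)silane (E/Z mixture)
Conditions: TMSCl, Et3N, DMF, 80 °C; distil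
Reagents that add atoms: chlorotrimethylsilane C[Si](C)(C)Cl
Why: Thermodynamic silyl enol ether formation supplies the C1/C2/C25 unit, and its geometry is irrelevant because C2 becomes sp2.

Step 16
Reactants: 27 (10S,11S)-epoxy dihydropyranyl polyene (cyclisation precursor); 29 trimethyl(prop-1-en-1-yloxy)silane (E/Z mixture)
Product: 32 10-O-trimethylsilyl-21-O-TBS (2Z,6R,10S,11S,21S)-enal, via bicyclic oxocarbenium triflate 30 (not isolated), via beta-alkoxy aldehyde 31 (not isolated)
Conditions: 29 (3 equiv), 2,6-di-tert-butyl-4-methylpyridine (0.5 equiv), TMSOTf (0.2 equiv), CH2Cl2, −78 °C, 1 h; then DBU (2 equiv), −78 to 0 °C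
Reagents that add atoms: none
Why: Proposed new method: TMSOTf silylates the tetrasubstituted oxirane and C6 of the cyclic enol ether, by far the strongest π-nucleophile in 27, opens the C11–O bond from the back through a chair transition state (attack at C10 would be a 5-endo closure), so C10 is retained, C11 is inverted and C6–H is set axial, anti to the C11 methyl, as in ring-A formation from oxidosqualene; the oxocarbenium ion 30 is then captured by 29 (Mukaiyama-type addition, with TMS transfer to O10 regenerating TMSOTf) and DBU expels the ring oxygen from 31 (E1cB, retro-oxa-Michael), placing the small formyl group syn to the crowded C6 methine (A1,3 strain, Z); the closest known reaction types are epoxide-initiated polyene cyclisation terminated by an enol ether, Mukaiyama addition to ketal-derived oxocarbenium ions and Grob-type ring-A cleavage.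

Step 17
Reactants: 32 10-O-trimethylsilyl-21-O-TBS (2Z,6R,10S,11S,21S)-enal
Product: 33 (2Z,6R,10S,11S,21S)-3,10,21-trihydroxy enal (22,23-olefin)
Conditions: TBAF (3 equiv), AcOH (1 equiv), THF, 0 °C to rt
Reagents that add atoms: none
Why: Buffered fluoride desilylation removes the tertiary TMS and the secondary TBS ethers together without epimerising C6 or isomerising the enal.

Step 18
Reactants: 33 (2Z,6R,10S,11S,21S)-3,10,21-trihydroxy enal (22,23-olefin)
Product: 34 CNP0161066.1 (target)
Conditions: VO(acac)2 (3 mol %), t-BuOOH (1.1 equiv), CH2Cl2, 0 °C; minor erythro epoxide removed by chromatography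
Reagents that add atoms: tert-butyl hydroperoxide CC(C)(C)OO
Why: Vanadium-catalysed hydroxyl-directed epoxidation touches only the allylic C22=C23 olefin (the enal is electron-poor and the other olefins have no nearby hydroxyl), and A1,3 strain from the cis methyl puts C21–H in the olefin plane, so oxygen arrives syn to the hydroxyl and the 21S alcohol gives the threo 22R oxirane.

**Compound list**
1 | but-3-yn-1-ol | C#CCCO | starting material
2 | dilithio alkynolate of 1 | [Li]C#CCCO[Li] | intermediate
3 | pent-2-yne-1,5-diol | OCC#CCCO | intermediate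
4 | alkenylmagnesium bromide (bis-alkoxide) | Br[Mg]OC/C(C)=C([Mg]Br)/CCO[Mg]Br | intermediate
5 | (E)-2,3-dimethylpent-2-ene-1,5-diol | OC/C(C)=C(C)/CCO | intermediate
6 | (2S,3S)-2,3-epoxy-2,3-dimethylpentane-1,5-diol | OC[C@]1(C)O[C@@]1(C)CCO | intermediate
7 | (2S,3S)-2,3-epoxy-5-iodo-2,3-dimethylpentan-1-ol | OC[C@]1(C)O[C@@]1(C)CCI | intermediate
8 | 3,4-dihydro-2H-pyran | C1=COCCC1 | starting material
9 | 6-lithio-3,4-dihydro-2H-pyran | [Li]C1=CCCCO1 | intermediate
10 | (2S,3S)-5-(3,4-dihydro-2H-pyran-6-yl)-2,3-epoxy-2,3-dimethylpentan-1-ol (C3–C12) | OC[C@]1(C)O[C@@]1(C)CCC2=CCCCO2 | intermediate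
11 | 3-methylbut-2-enal (prenal) | CC(C)=CC=O | starting material
12 | allenylboronic acid pinacol ester | C=C=CB1OC(C)(C)C(C)(C)O1 | starting material
13 | (S)-6-methylhept-5-en-1-yn-4-ol | C#CC[C@H](O)C=C(C)C | intermediate
14 | TBS ether of 13 | C#CC[C@H](O[Si](C)(C)C(C)(C)C)C=C(C)C | intermediate
15 | (E)-alkenyl(dimethyl)alane from 14 | C[Al](C)/C=C(\C)C[C@H](O[Si](C)(C)C(C)(C)C)C=C(C)C | intermediate
16 | (1E,4S)-4-(TBSO)-1-iodo-2,6-dimethylhepta-1,5-diene (C18–C24) | I/C=C(\C)C[C@H](O[Si](C)(C)C(C)(C)C)C=C(C)C | intermediate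
17 | (E)-alkenyl(dimethyl)alane from 1 (O-aluminated) | C[Al](C)/C=C(\C)CCO[Al](C)C | intermediate
18 | (E)-3-methylpent-2-ene-1,5-diol | OC/C=C(\C)CCO | intermediate
19 | (E)-5-chloro-3-methylpent-3-en-1-ol | ClC/C=C(\C)CCO | intermediate
20 | (E)-3-methyl-5-(phenylsulfonyl)pent-3-en-1-ol | O=S(=O)(C/C=C(\C)CCO)c1ccccc1 | intermediate
21 | (E)-5-iodo-3-methylpent-2-en-1-yl phenyl sulfone | O=S(=O)(C/C=C(\C)CCI)c1ccccc1 | intermediate
22 | alkylzinc iodide from 21 | O=S(=O)(C/C=C(\C)CC[Zn]I)c1ccccc1 | intermediate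
23 | (2E,6E,9S)-9-(TBSO)-farnesyl phenyl sulfone (C13–C24) | O=S(=O)(C/C=C(\C)CC/C=C(\C)C[C@H](O[Si](C)(C)C(C)(C)C)C=C(C)C)c1ccccc1 | intermediate
24 | epoxy triflate of 10 | O=S(=O)(OC[C@]1(C)O[C@@]1(C)CCC2=CCCCO2)C(F)(F)F | intermediate
25 | α-lithiated sulfone of 23 | [Li]C(/C=C(\C)CC/C=C(\C)C[C@H](O[Si](C)(C)C(C)(C)C)C=C(C)C)S(=O)(=O)c1ccccc1 | intermediate
26 | C13-phenylsulfonyl epoxy polyene (C13 epimers) | O=S(=O)(c1ccccc1)C(C[C@]2(C)O[C@@]2(C)CCC3=CCCCO3)/C=C(\C)CC/C=C(\C)C[C@H](O[Si](C)(C)C(C)(C)C)C=C(C)C | intermediate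
27 | (10S,11S)-epoxy dihydropyranyl polyene (C3–C24) | C1(CC[C@]2(C)O[C@@]2(C)CC/C=C(\C)CC/C=C(\C)C[C@H](O[Si](C)(C)C(C)(C)C)C=C(C)C)=CCCCO1 | intermediate
28 | propanal | CCC=O | starting material
29 | trimethyl(prop-1-en-1-yloxy)silane (E/Z) | CC=CO[Si](C)(C)C | intermediate
30 | bicyclic oxocarbenium triflate | [O+]1=C2CC[C@](C)(O[Si](C)(C)C)[C@@](C)(CC/C=C(\C)CC/C=C(\C)C[C@H](O[Si](C)(C)C(C)(C)C)C=C(C)C)[C@@H]2CCC1.[O-]S(=O)(=O)C(F)(F)F | intermediate
31 | β-alkoxy aldehyde (C2/C7 epimers, both centres lost in the same step) | O=CC(C)C12CC[C@](C)(O[Si](C)(C)C)[C@@](C)(CC/C=C(\C)CC/C=C(\C)C[C@H](O[Si](C)(C)C(C)(C)C)C=C(C)C)[C@@H]1CCCO2 | intermediate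
32 | 10-O-TMS-21-O-TBS (2Z,6R,10S,11S,21S)-enal | C/C(C=O)=C1\CC[C@](C)(O[Si](C)(C)C)[C@@](C)(CC/C=C(\C)CC/C=C(\C)C[C@H](O[Si](C)(C)C(C)(C)C)C=C(C)C)[C@@H]1CCCO | intermediate
33 | (2Z,6R,10S,11S,21S)-trihydroxy enal with 22,23-olefin | C/C(C=O)=C1\CC[C@](C)(O)[C@@](C)(CC/C=C(\C)CC/C=C(\C)C[C@H](O)C=C(C)C)[C@@H]1CCCO | intermediate
34 | CNP0161066.1 | C/C(C=O)=C1\CC[C@](C)(O)[C@@](C)(CC/C=C(\C)CC/C=C(\C)C[C@H](O)[C@H]2OC2(C)C)[C@@H]1CCCO | target

**Totals**
Total step count: 18.
Longest linear sequence: 10 (steps 1, 2, 3, 4, 5, 13, 14, 16, 17, 18).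

**Steps most likely to fail**

Step 16 (three-component cyclisation, capture and fragmentation). The risks are Meinwald rearrangement of the oxirane, slow capture of the hindered cation 30 by the weakly nucleophilic 29, and a poor Z/E ratio. The fallback sets out from 27 and comes back at 32. Only the ring is closed, using stoichiometric TMSOTf and 2,6-lutidine at −78 °C, and the cation is quenched with methanol to isolate the bicyclic methyl ketal F1. F1 is re-ionised with catalytic TMSOTf in the presence of the much more nucleophilic silyl ketene acetal of methyl propanoate, giving the β-alkoxy ester F2. KOt-Bu opens the pyran by E1cB to the hydroxy enoate F3, where the geometric isomers can be separated. DIBAL-H gives the allylic alcohol F4, and MnO2 oxidises only the allylic hydroxyl to give 32.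

Step 13 (alkylation of a hindered epoxy triflate that carries an enol ether; the same detour also avoids the hydride step 14). The fallback sets out from 10 and 16 and comes back at 27 without any sulfone.
- Left half: Parikh–Doering oxidation of 10 gives the epoxy aldehyde F5, and Wittig methylenation gives the vinyl epoxide F6. 9-BBN adds to the terminal carbon to give the B-alkyl borane F7, which is used in situ.
- Right half: 16 is coupled (Negishi) with 4-(trimethylsilyl)but-3-yn-1-ylzinc iodide to give the silyl enyne F8. K2CO3/MeOH gives the terminal alkyne F9. Zr-catalysed carboalumination and iodinolysis give the dienyl iodide F10.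
- Union: B-alkyl Suzuki coupling of F7 with F10 (PdCl2(dppf), Cs2CO3, DMF–H2O) forms C13–C14 and gives 27.

Step 2 (one-pot methylation of the hindered, chelated alkenyl Grignard). The fallback sets out from 3 and comes back at 5. The carbomagnesiation mixture is quenched with iodine to isolate the (Z)-iodoalkene diol F11. The second methyl group is then introduced by Pd-catalysed Negishi cross-coupling with Me2Zn, with retention, giving 5.

**Further compounds**
F1 | step 16 | bicyclic methyl ketal (10-O-TMS, 21-O-TBS) | COC12CC[C@](C)(O[Si](C)(C)C)[C@@](C)(CC/C=C(\C)CC/C=C(\C)C[C@H](O[Si](C)(C)C(C)(C)C)C=C(C)C)[C@@H]1CCCO2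
F2 | step 16 | β-alkoxy methyl ester | COC(=O)C(C)C12CC[C@](C)(O[Si](C)(C)C)[C@@](C)(CC/C=C(\C)CC/C=C(\C)C[C@H](O[Si](C)(C)C(C)(C)C)C=C(C)C)[C@@H]1CCCO2
F3 | step 16 | (2Z)-hydroxy enoate | C/C(C(=O)OC)=C1\CC[C@](C)(O[Si](C)(C)C)[C@@](C)(CC/C=C(\C)CC/C=C(\C)C[C@H](O[Si](C)(C)C(C)(C)C)C=C(C)C)[C@@H]1CCCO
F4 | step 16 | (2Z)-allylic alcohol | C/C(CO)=C1\CC[C@](C)(O[Si](C)(C)C)[C@@](C)(CC/C=C(\C)CC/C=C(\C)C[C@H](O[Si](C)(C)C(C)(C)C)C=C(C)C)[C@@H]1CCCO
F5 | step 13 | epoxy aldehyde from 10 | O=C[C@]1(C)O[C@@]1(C)CCC2=CCCCO2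
F6 | step 13 | vinyl epoxide | C=C[C@]1(C)O[C@@]1(C)CCC2=CCCCO2
F7 | step 13 | B-alkyl-9-BBN | B1(CC[C@]2(C)O[C@@]2(C)CCC3=CCCCO3)C4CCCC1CCC4
F8 | step 13 | silyl enyne (C14–C24) | C[Si](C)(C)C#CCC/C=C(\C)C[C@H](O[Si](C)(C)C(C)(C)C)C=C(C)C
F9 | step 13 | terminal enyne (C14–C24) | C#CCC/C=C(\C)C[C@H](O[Si](C)(C)C(C)(C)C)C=C(C)C
F10 | step 13 | (1E,5E)-dienyl iodide (C14–C24) | I/C=C(\C)CC/C=C(\C)C[C@H](O[Si](C)(C)C(C)(C)C)C=C(C)C
F11 | step 2 | (Z)-3-iodo-2-methylpent-2-ene-1,5-diol | OC/C(C)=C(I)/CCO
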